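Product hardly showed in the earlier runs: the north-east run had 3.7% of it at 90.0 s, with starting material already down to 73.0%. So I took something to stand between the two, and I used the loss of starting material as the clock of each flask.

all flasks: starting material 14 mM; coupling partner 14.7 mM

|  | free catalyst | impurity | remark |
|---|---|---|---|
| south | 36 µM | 14 µM | run made earlier |
| east | 36 µM | 22 µM | run made earlier |
| north-east | 54 µM | 29 µM | run made earlier |
| flask | 36 µM | 29 µM |  |

| run | time / s | product / % | starting material / % |
|---|---|---|---|
| south | 15.0 | 0 | 95.1 |
| south | 30.0 | 0.8 | 90.7 |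
| south | 40.0 | 0.8 | 87.3 |
| south | 60.0 | 2.5 | 82.2 |
| south | 80.0 | 3.5 | 77.9 |
| south | 90.0 | 2.7 | 75.6 |
| east | 10.0 | 0 | 95.9 |
| east | 15.0 | 0 | 96.6 |
| east | 25.0 | 0.7 | 94.0 |
| east | 40.0 | 0.5 | 91.5 |
| east | 60.0 | 0.2 | 87.9 |
| east | 80.0 | 1.0 | 84.0 |
| east | 90.0 | 1.2 | 83.1 |
| north-east | 10.0 | 0.2 | 94.6 |
| north-east | 25.0 | 0.8 | 91.1 |
| north-east | 40.0 | 1.2 | 86.6 |
| north-east | 60.0 | 3.2 | 80.4 |
| north-east | 90.0 | 3.7 | 73.0 |

(scatter of a reading: 0.5 percentage points)

- no earlier run changes the charge of coupling partner; that part of a forecast is a guess

* apparent order in coupling partner when 30% of the starting material are converted (percent change of the rate of making product for one percent more coupling partner charged)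
* factor on the rate of making product when 30% of the starting material are converted if coupling partner is charged twice over

The bench rule says that equal catalyst charges give equal rates. I tried it on the south and east runs, both charged 36 µM, and it failed: at 90.0 s the east run kept more starting material, 83.1% against 75.6%. Their ratios of impurity to catalyst, 0.389 and 0.611, were too large for the rule, and the flask's ratio is 0.806.

I therefore replaced the charge by the live catalyst, the catalyst charged minus the impurity charged, which is 7.00 µM in the flask. With live catalyst steady, the loss is pseudo-first-order. From 25.0 s on, the north-east run read 0.204 min⁻¹ and the east run 0.114 min⁻¹, a ratio of 1.79, while their live catalysts stand at 1.79. Scaling the north-east reading to the flask gave 0.0572 min⁻¹, so I expected 30% conversion after 6.23 min.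

For the partner I had two ends: order 1 if its step is slow, order 0 if it is fast. No earlier run changes the partner charge, so where the order lay between those ends stayed a guess of mine.

The forecast gave order 0.6 (0 to 1.1) and factor 1.5 (1 to 2.2), noting “Every run used the same partner charge, so its order is not measured”.

The flask gives order 0.38, factor 1.23, and 30% conversion at 5.99 min.

    starting material + free catalyst → free catalyst + open intermediate (k = 146 M⁻¹ s⁻¹)
    free catalyst + open intermediate ⇌ catalyst intermediate (K = 120 M⁻¹, k = 248 M⁻¹ s⁻¹)
    coupling partner + catalyst intermediate → free catalyst + product (k = 290 M⁻¹ s⁻¹)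
    free catalyst + impurity → spent catalyst (k = 14100 M⁻¹ s⁻¹)

At 2.00 min the flask held 80.6% of its catalyst as spent catalyst, and free catalyst plus catalyst intermediate came to 19.4%, against a live share of 19.4%. The charge over the live catalyst is 5.14, and the same flask without the step from free catalyst and impurity to spent catalyst makes product, at 30% conversion, at a multiple of 5.14.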